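**Plan**

1. Colpol is cut first at the ring A C–Br bond (back to C–SiMe3), then at three C–C bonds of ring A: C5–C6, C1–C2 and C2–C3 (ring A numbered C1 = chain-bearing carbon, C2 = C–OH, C3 = CH, C4 = C–Br, C5 = C–OMe, C6 = CH).
2. Ring A has its free OH (C2) para to its only OMe (C5), the butenyl chain (C1) ortho to the OH and the bromine (C4) ortho to the OMe; this is the pattern that a methoxy(alkenyl)carbene chromium complex, one CO and a terminal alkyne assemble.
3. The alkyne partner, a (Z)-hex-4-en-1-yne carrying ring B, is cut at the allyl–alkynyl bond, at the alkene (back to an alkyne) and at the benzyl–alkynyl bond, giving a ring B benzyl bromide, propargyl alcohol and ethynylmagnesium bromide.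
4. Forward: the ring B ester is silylated, reduced and brominated; the four-carbon chain and then the ethynyl group are joined by two copper-catalysed Grignard couplings; ring A is built last around the terminal alkyne by carbene benzannulation.
5. End game: the ring B silyl ethers are exchanged for acetates, the aryl silane is converted to the aryl bromide by ipso substitution, and the three acetates are removed.
6. There is no stereocentre; the only stereo element, the Z double bond, comes from cis-semihydrogenation of the butynol over poisoned palladium and is carried unchanged to the end.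

Key step: step 9

Remark: ring B is carried as its bis(tert-butyldimethylsilyl) ether because aryl acetates would not survive steps 2, 4 and 7, and it is switched to the diacetate only before step 12, where silyl ethers would leave ring B open to bromination. Compounds 1, 5, 10, 12 and 13 are taken as commercial.

**Route**

Step 1
Reactants: 1 methyl 4-bromo-3,5-dihydroxybenzoate
Product: 2 methyl 4-bromo-3,5-bis(tert-butyldimethylsilyloxy)benzoate
Conditions: TBSCl (2.5 equiv), imidazole (5 equiv), DMF, rt
Reagents that add atoms: tert-butyldimethylsilyl chloride, CC(C)(C)[Si](C)(C)Cl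
Why: Imidazole-promoted O-silylation of both phenols masks them against the hydride and organomagnesium reagents that follow, while the ester is untouched.

Step 2
Reactants: 2 methyl 4-bromo-3,5-bis(tert-butyldimethylsilyloxy)benzoate
Product: 3 [4-bromo-3,5-bis(tert-butyldimethylsilyloxy)phenyl]methanol
Conditions: i-Bu2AlH (2.5 equiv), CH2Cl2, −78 to 0 °C; then aq. potassium sodium tartrate
Reagents that add atoms: none
Why: Aluminium hydride reduction of the ester to the benzylic alcohol should leave the aryl bromide and the aryl silyl ethers intact at low temperature.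

Step 3
Reactants: 3 [4-bromo-3,5-bis(tert-butyldimethylsilyloxy)phenyl]methanol
Product: 4 2-bromo-5-(bromomethyl)-1,3-bis(tert-butyldimethylsilyloxy)benzene
Conditions: CBr4, PPh3, CH2Cl2, 0 °C
Reagents that add atoms: carbon tetrabromide, BrC(Br)(Br)Br
Why: The Appel reaction converts the primary benzylic alcohol into the bromide under neutral conditions that the silyl ethers tolerate.

Step 4
Reactants: 4 2-bromo-5-(bromomethyl)-1,3-bis(tert-butyldimethylsilyloxy)benzene; 5 propargyl alcohol
Product: 7 4-[4-bromo-3,5-bis(tert-butyldimethylsilyloxy)phenyl]but-2-yn-1-ol, via bromomagnesium 3-(bromomagnesio)prop-2-yn-1-olate 6 (not isolated)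
Conditions: 5 (3 equiv), EtMgBr (6 equiv), THF, 0 °C to rt; then CuCl (10 mol %), 4, THF, 60 °C
Reagents that add atoms: none
Why: Copper-catalysed coupling of an alkynyl Grignard reagent with a benzylic bromide should alkylate the doubly metallated propargyl alcohol at carbon, and alkynylmagnesium species do not exchange with the aryl bromide.

Step 5
Reactants: 7 4-[4-bromo-3,5-bis(tert-butyldimethylsilyloxy)phenyl]but-2-yn-1-ol
Product: 8 (Z)-4-[4-bromo-3,5-bis(tert-butyldimethylsilyloxy)phenyl]but-2-en-1-ol
Conditions: H2 (1 atm), Pd/CaCO3 poisoned with Pb(OAc)2, quinoline, EtOAc, rt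
Reagents that add atoms: none
Why: Lindlar-type semihydrogenation delivers both hydrogens to the same face of the alkyne on the poisoned palladium surface, which sets the Z geometry and should stop short of over-reduction or loss of the aryl bromide.

Step 6
Reactants: 8 (Z)-4-[4-bromo-3,5-bis(tert-butyldimethylsilyloxy)phenyl]but-2-en-1-ol
Product: 9 2-bromo-5-[(Z)-4-bromobut-2-enyl]-1,3-bis(tert-butyldimethylsilyloxy)benzene
Conditions: CBr4, PPh3, CH2Cl2, −20 to 0 °C
Reagents that add atoms: carbon tetrabromide, BrC(Br)(Br)Br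
Why: The Appel reaction displaces the oxyphosphonium group at the primary allylic carbon by direct SN2 attack at low temperature, so neither allylic transposition nor loss of the Z geometry is expected.

Step 7
Reactants: 9 2-bromo-5-[(Z)-4-bromobut-2-enyl]-1,3-bis(tert-butyldimethylsilyloxy)benzene; 10 ethynylmagnesium bromide
Product: 11 (Z)-6-[4-bromo-3,5-bis(tert-butyldimethylsilyloxy)phenyl]hex-4-en-1-yne
Conditions: 10 (4 equiv, THF solution), CuCl (10 mol %), THF, 0 °C to rt
Reagents that add atoms: none
Why: Copper-catalysed coupling of an alkynyl Grignard reagent with a primary allylic bromide should give the linear skipped enyne with the Z alkene retained, and the excess of acetylide suppresses a second alkylation.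

Step 8
Reactants: 12 (1-bromovinyl)trimethylsilane; 13 chromium hexacarbonyl
Product: 16 pentacarbonyl[methoxy(1-trimethylsilylethenyl)carbene]chromium, via [1-(trimethylsilyl)vinyl]lithium 14 (not isolated), via lithium pentacarbonyl[1-oxido-2-(trimethylsilyl)prop-2-enylidene]chromate 15 (not isolated)
Conditions: t-BuLi (2 equiv), Et2O, −78 °C; Cr(CO)6, Et2O, −78 °C to rt; Me3OBF4, CH2Cl2, 0 °C
Reagents that add atoms: trimethyloxonium tetrafluoroborate, C[O+](C)C.F[B-](F)(F)F
Why: This is the Fischer carbene synthesis, in which bromine–lithium exchange gives the vinyllithium, its addition to a CO ligand gives the acylchromate, and O-methylation gives the methoxycarbene, as for 1-alkyl-substituted alkenyllithiums.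

Step 9
Reactants: 11 (Z)-6-[4-bromo-3,5-bis(tert-butyldimethylsilyloxy)phenyl]hex-4-en-1-yne; 16 pentacarbonyl[methoxy(1-trimethylsilylethenyl)carbene]chromium
Product: 18 2-[(Z)-4-[4-bromo-3,5-bis(tert-butyldimethylsilyloxy)phenyl]but-2-enyl]-4-methoxy-5-(trimethylsilyl)phenol, via tricarbonyl(η6-arene)chromium complex of the phenol 17 (not isolated)
Conditions: 16 (1.5 equiv), degassed THF, 50 °C, argon; then air, silica gel, Et2O, rt
Reagents that add atoms: none
Why: Thermal loss of one CO from 16 opens a site on zerovalent chromium for the terminal alkyne of 11, which inserts into the Cr=C bond with its unsubstituted carbon bonding to the carbene carbon (C5–C6), and CO insertion at the new carbene carbon then gives a chromium-bound dienylketene (C1–C2). Ring A closes by a 6π electrocyclization of this dienylketene that joins the ketene carbon to the vinyl CH2 (C2–C3), and the cyclohexadienone so formed, which has two hydrogens on its sp3 carbon, tautomerises to the phenol held as the Cr(CO)3 complex 17, from which air releases 18. The closest known reaction type is the Dötz benzannulation of 1-substituted alkenyl(methoxy)carbene pentacarbonylchromium complexes with terminal alkynes, here with a 1-silyl in place of a 1-alkyl substituent. No stereocentre is formed and the Z alkene is a spectator. Regiochemistry rests on the steric bias of the terminal alkyne, which places the butenyl chain next to the CO-derived phenol carbon and the hydrogen next to the methoxy carbon, and the silyl group ends on C4 because it sits on the carbene-bound vinyl carbon. The alkyne should react in preference to the skipped alkene because unactivated 1,2-dialkyl alkenes are inert to alkoxycarbene complexes at this temperature and an intramolecular cyclopropanation by the vinylcarbene intermediate would have to form a bicyclo[1.1.0]butane.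

Step 10
Reactants: 18 2-[(Z)-4-[4-bromo-3,5-bis(tert-butyldimethylsilyloxy)phenyl]but-2-enyl]-4-methoxy-5-(trimethylsilyl)phenol
Product: 19 2-bromo-5-[(Z)-4-[2-hydroxy-5-methoxy-4-(trimethylsilyl)phenyl]but-2-enyl]benzene-1,3-diol
Conditions: n-Bu4NF (2.5 equiv), AcOH (2.5 equiv), THF, 0 °C to rt
Reagents that add atoms: none
Why: Buffered fluoride cleaves the two aryl Si–O bonds, whereas the aryl C–SiMe3 bond on the electron-rich ring A should not be attacked under these conditions.

Step 11
Reactants: 19 2-bromo-5-[(Z)-4-[2-hydroxy-5-methoxy-4-(trimethylsilyl)phenyl]but-2-enyl]benzene-1,3-diol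
Product: 20 2-[(Z)-4-(3,5-diacetoxy-4-bromophenyl)but-2-enyl]-4-methoxy-5-(trimethylsilyl)phenyl acetate
Conditions: Ac2O (6 equiv), pyridine, DMAP (cat.), CH2Cl2, 0 °C to rt
Reagents that add atoms: acetic anhydride, CC(=O)OC(C)=O
Why: DMAP-catalysed acylation of all three phenols turns the hydroxyl groups into weak donors, so that ring B is deactivated and the methoxy group alone directs the electrophile in ring A.

Step 12
Reactants: 20 2-[(Z)-4-(3,5-diacetoxy-4-bromophenyl)but-2-enyl]-4-methoxy-5-(trimethylsilyl)phenyl acetate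
Product: 21 5-bromo-2-[(Z)-4-(3,5-diacetoxy-4-bromophenyl)but-2-enyl]-4-methoxyphenyl acetate
Conditions: NBS (1.05 equiv), MeCN, 0 °C, dark
Reagents that add atoms: N-bromosuccinimide, O=C1CCC(=O)N1Br
Why: Electrophilic ipso-bromodesilylation should occur at the silicon-bearing carbon, which is ortho to the methoxy group and para to the alkyl chain and gives a cation stabilised beta to silicon, while NBS in acetonitrile without light is known to brominate activated arenes in the presence of isolated alkenes.

Step 13
Reactants: 21 5-bromo-2-[(Z)-4-(3,5-diacetoxy-4-bromophenyl)but-2-enyl]-4-methoxyphenyl acetate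
Product: 22 colpol, 2-bromo-5-[(Z)-4-(4-bromo-2-hydroxy-5-methoxyphenyl)but-2-enyl]benzene-1,3-diol
Conditions: K2CO3 (0.2 equiv), MeOH, 0 °C to rt, argon; then aq. NH4Cl
Reagents that add atoms: none
Why: Base-catalysed methanolysis (transesterification) of the three aryl acetates is mild enough to leave the methyl ether, both aryl bromides and the skipped Z alkene unchanged.

**Compound list**

1 | methyl 4-bromo-3,5-dihydroxybenzoate | COC(=O)c1cc(O)c(Br)c(O)c1 | starting material
2 | methyl 4-bromo-3,5-bis(tert-butyldimethylsilyloxy)benzoate | COC(=O)c1cc(O[Si](C)(C)C(C)(C)C)c(Br)c(O[Si](C)(C)C(C)(C)C)c1 | intermediate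
3 | [4-bromo-3,5-bis(tert-butyldimethylsilyloxy)phenyl]methanol | OCc1cc(O[Si](C)(C)C(C)(C)C)c(Br)c(O[Si](C)(C)C(C)(C)C)c1 | intermediate
4 | 2-bromo-5-(bromomethyl)-1,3-bis(tert-butyldimethylsilyloxy)benzene | BrCc1cc(O[Si](C)(C)C(C)(C)C)c(Br)c(O[Si](C)(C)C(C)(C)C)c1 | intermediate
5 | propargyl alcohol | C#CCO | starting material
6 | bromomagnesium 3-(bromomagnesio)prop-2-yn-1-olate | Br[Mg]C#CCO[Mg]Br | intermediate (not isolated)
7 | 4-[4-bromo-3,5-bis(tert-butyldimethylsilyloxy)phenyl]but-2-yn-1-ol | OCC#CCc1cc(O[Si](C)(C)C(C)(C)C)c(Br)c(O[Si](C)(C)C(C)(C)C)c1 | intermediate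
8 | (Z)-4-[4-bromo-3,5-bis(tert-butyldimethylsilyloxy)phenyl]but-2-en-1-ol | OC/C=C\Cc1cc(O[Si](C)(C)C(C)(C)C)c(Br)c(O[Si](C)(C)C(C)(C)C)c1 | intermediate
9 | 2-bromo-5-[(Z)-4-bromobut-2-enyl]-1,3-bis(tert-butyldimethylsilyloxy)benzene | BrC/C=C\Cc1cc(O[Si](C)(C)C(C)(C)C)c(Br)c(O[Si](C)(C)C(C)(C)C)c1 | intermediate
10 | ethynylmagnesium bromide | C#C[Mg]Br | starting material
11 | (Z)-6-[4-bromo-3,5-bis(tert-butyldimethylsilyloxy)phenyl]hex-4-en-1-yne | C#CC/C=C\Cc1cc(O[Si](C)(C)C(C)(C)C)c(Br)c(O[Si](C)(C)C(C)(C)C)c1 | intermediate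
12 | (1-bromovinyl)trimethylsilane | C=C(Br)[Si](C)(C)C | starting material
13 | chromium hexacarbonyl | O=C=[Cr](=C=O)(=C=O)(=C=O)(=C=O)=C=O | starting material
14 | [1-(trimethylsilyl)vinyl]lithium | [Li]C(=C)[Si](C)(C)C | intermediate (not isolated)
15 | lithium pentacarbonyl[1-oxido-2-(trimethylsilyl)prop-2-enylidene]chromate | [Li+].[O-]C(C(=C)[Si](C)(C)C)=[Cr](=C=O)(=C=O)(=C=O)(=C=O)=C=O | intermediate (not isolated)
16 | pentacarbonyl[methoxy(1-trimethylsilylethenyl)carbene]chromium | COC(C(=C)[Si](C)(C)C)=[Cr](=C=O)(=C=O)(=C=O)(=C=O)=C=O | intermediate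
17 | tricarbonyl(η6-arene)chromium complex of phenol 18, metal on ring A (written as arene and Cr(CO)3 fragment joined by a dot) | COc1cc(C/C=C\Cc2cc(O[Si](C)(C)C(C)(C)C)c(Br)c(O[Si](C)(C)C(C)(C)C)c2)c(O)cc1[Si](C)(C)C.O=C=[Cr](=C=O)=C=O | intermediate (not isolated)
18 | 2-[(Z)-4-[4-bromo-3,5-bis(tert-butyldimethylsilyloxy)phenyl]but-2-enyl]-4-methoxy-5-(trimethylsilyl)phenol | COc1cc(C/C=C\Cc2cc(O[Si](C)(C)C(C)(C)C)c(Br)c(O[Si](C)(C)C(C)(C)C)c2)c(O)cc1[Si](C)(C)C | intermediate
19 | 2-bromo-5-[(Z)-4-[2-hydroxy-5-methoxy-4-(trimethylsilyl)phenyl]but-2-enyl]benzene-1,3-diol | COc1cc(C/C=C\Cc2cc(O)c(Br)c(O)c2)c(O)cc1[Si](C)(C)C | intermediate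
20 | 2-[(Z)-4-(3,5-diacetoxy-4-bromophenyl)but-2-enyl]-4-methoxy-5-(trimethylsilyl)phenyl acetate | COc1cc(C/C=C\Cc2cc(OC(C)=O)c(Br)c(OC(C)=O)c2)c(OC(C)=O)cc1[Si](C)(C)C | intermediate
21 | 5-bromo-2-[(Z)-4-(3,5-diacetoxy-4-bromophenyl)but-2-enyl]-4-methoxyphenyl acetate | COc1cc(C/C=C\Cc2cc(OC(C)=O)c(Br)c(OC(C)=O)c2)c(OC(C)=O)cc1Br | intermediate
22 | colpol, 2-bromo-5-[(Z)-4-(4-bromo-2-hydroxy-5-methoxyphenyl)but-2-enyl]benzene-1,3-diol | COc1cc(C/C=C\Cc2cc(O)c(Br)c(O)c2)c(O)cc1Br | target

**Step count**

Total: 13 steps. Longest linear sequence: 12 steps (steps 1–7 and 9–13); step 8 is a one-step branch.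

**Steps most likely to fail**

Step 9. The 1-silylvinyl carbene complex may decompose or lose its silyl group before it takes up the alkyne, or the vinylcarbene intermediate may cyclise without CO insertion, so that phenol formation is eroded. The fallback sets out from 11 and 13 and comes back at 21. The 2-silylvinyl isomer of the carbene complex, a known and stable stand-in for the unsubstituted vinylcarbene complex, is used instead: pentacarbonyl[methoxy((E)-2-(trimethylsilyl)ethenyl)carbene]chromium F1, made from 13 and (E)-(2-bromovinyl)trimethylsilane as in step 8. Benzannulation with 11 under the conditions of step 9 should give, once the carbon-bound silyl group has shifted to the phenol oxygen at the cyclohexadienone stage, [2-[(Z)-4-[4-bromo-3,5-bis(tert-butyldimethylsilyloxy)phenyl]but-2-enyl]-4-methoxyphenoxy]trimethylsilane F2, in which C3 and C4 of ring A carry hydrogen. n-Bu4NF/AcOH would remove all three O-silyl groups to give 2-bromo-5-[(Z)-4-(2-hydroxy-5-methoxyphenyl)but-2-enyl]benzene-1,3-diol F3, and Ac2O/pyridine would give 2-[(Z)-4-(3,5-diacetoxy-4-bromophenyl)but-2-enyl]-4-methoxyphenyl acetate F4. NBS in MeCN should then brominate F4 at C4, the less hindered of the two positions ortho to the methoxy group and para to the chain, to reach 21. The C–Br bond is then placed by the directing effects of ring A and not by ipso substitution.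

Step 12. Electrophilic bromine may attack the Z double bond or a free CH position of ring A in competition with ipso substitution. The fallback sets out from 20 and comes back at 21, and keeps electrophilic bromine away from the alkene. Ipso-borodesilylation of 20 with BCl3 (CH2Cl2, 0 °C) should give 5-(dichloroboranyl)-2-[(Z)-4-(3,5-diacetoxy-4-bromophenyl)but-2-enyl]-4-methoxyphenyl acetate F5. Pinacol and Et3N would convert it into 2-[(Z)-4-(3,5-diacetoxy-4-bromophenyl)but-2-enyl]-4-methoxy-5-(4,4,5,5-tetramethyl-1,3,2-dioxaborolan-2-yl)phenyl acetate F6. Copper-mediated bromodeboronation of F6 (CuBr2, MeOH/H2O, 80 °C) should then give 21; if acetates are partly lost in this last operation, the crude product would be re-acetylated as in step 11.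

Step 7. The copper-catalysed allylic substitution may leak to SN2′ attack, may isomerise the Z alkene through allylcopper intermediates, or may alkylate the product acetylide a second time. The fallback sets out from 4 and comes back at 11, and introduces the five-carbon unit in one piece before the alkene exists. The bromomagnesium acetylide of 1-(trimethylsilyl)penta-1,4-diyne (EtMgBr, THF) would be coupled with 4 under CuCl catalysis to give [6-[4-bromo-3,5-bis(tert-butyldimethylsilyloxy)phenyl]hexa-1,4-diynyl]trimethylsilane F7. Semihydrogenation over Pd/CaCO3 poisoned with Pb(OAc)2, which reduces the dialkyl alkyne much faster than the silyl-capped one, should give [(Z)-6-[4-bromo-3,5-bis(tert-butyldimethylsilyloxy)phenyl]hex-4-en-1-ynyl]trimethylsilane F8. Removal of the alkynyl silyl group with AgNO3 (cat.) in acetone/H2O, which spares aryl silyl ethers, would then give 11.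

**Further compounds**

F1 | step 9 | pentacarbonyl[methoxy((E)-2-(trimethylsilyl)ethenyl)carbene]chromium | COC(/C=C/[Si](C)(C)C)=[Cr](=C=O)(=C=O)(=C=O)(=C=O)=C=O
F2 | step 9 | [2-[(Z)-4-[4-bromo-3,5-bis(tert-butyldimethylsilyloxy)phenyl]but-2-enyl]-4-methoxyphenoxy]trimethylsilane | COc1ccc(O[Si](C)(C)C)c(C/C=C\Cc2cc(O[Si](C)(C)C(C)(C)C)c(Br)c(O[Si](C)(C)C(C)(C)C)c2)c1
F3 | step 9 | 2-bromo-5-[(Z)-4-(2-hydroxy-5-methoxyphenyl)but-2-enyl]benzene-1,3-diol | COc1ccc(O)c(C/C=C\Cc2cc(O)c(Br)c(O)c2)c1
F4 | step 9 | 2-[(Z)-4-(3,5-diacetoxy-4-bromophenyl)but-2-enyl]-4-methoxyphenyl acetate | COc1ccc(OC(C)=O)c(C/C=C\Cc2cc(OC(C)=O)c(Br)c(OC(C)=O)c2)c1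
F5 | step 12 | 5-(dichloroboranyl)-2-[(Z)-4-(3,5-diacetoxy-4-bromophenyl)but-2-enyl]-4-methoxyphenyl acetate | COc1cc(C/C=C\Cc2cc(OC(C)=O)c(Br)c(OC(C)=O)c2)c(OC(C)=O)cc1B(Cl)Cl
F6 | step 12 | 2-[(Z)-4-(3,5-diacetoxy-4-bromophenyl)but-2-enyl]-4-methoxy-5-(4,4,5,5-tetramethyl-1,3,2-dioxaborolan-2-yl)phenyl acetate | COc1cc(C/C=C\Cc2cc(OC(C)=O)c(Br)c(OC(C)=O)c2)c(OC(C)=O)cc1B1OC(C)(C)C(C)(C)O1
F7 | step 7 | [6-[4-bromo-3,5-bis(tert-butyldimethylsilyloxy)phenyl]hexa-1,4-diynyl]trimethylsilane | C[Si](C)(C)C#CCC#CCc1cc(O[Si](C)(C)C(C)(C)C)c(Br)c(O[Si](C)(C)C(C)(C)C)c1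
F8 | step 7 | [(Z)-6-[4-bromo-3,5-bis(tert-butyldimethylsilyloxy)phenyl]hex-4-en-1-ynyl]trimethylsilane | C[Si](C)(C)C#CC/C=C\Cc1cc(O[Si](C)(C)C(C)(C)C)c(Br)c(O[Si](C)(C)C(C)(C)C)c1
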